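**Retrosynthetic overview**
1. Locants (terpenoid numbering): ring A = C1–C5 and C10; ring B = C5–C10; C11 = formyl carbon on C9; C8 carries CH3 and C14; oxolane ring = C13–C14–C15–O–C16; C12 = acetoxymethyl carbon.
2. 36 ⇐ sulfoxide syn-elimination (C13=C16), C11 oxidation and C9=C11 hydroboration ⇐ 2-acetoxy-5-phenylthio-oxolane 31 ⇐ thio-lactone 26 ⇐ Ireland–Claisen acid 24 (C8–C14 bond) ⇐ allylic alcohol 13 + acid 20.
3. 13 ⇐ decalin β-keto ester 10 ⇐ (3+3) annulation of β-cyclogeranyl acetate 3 with the bis(silyl) dienol ether 8 of an 8-phenylmenthyl acetoacetate, forming C6–C7 and C9–C10 in one operation.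
4. Enabling feature: the formyl carbon C11 on C9, next to quaternary C8, makes C7–C8–C9–C11 a masked acetoacetate (γ-C, ketone C, α-C, ester C); C6–C5–C10 of rings A/B is the allyl unit of β-cyclogeraniol; the two new ring-B bonds are 1,4-related.
5. Ring order and stereocontrol: ring A is bought (β-cyclocitral), ring B forms in the key step, the oxolane ring forms in step 14 and its enol ether in step 19; the bought auxiliary sets C5 and C10, a chair Claisen on the α-face sets C8 and C14, α-face hydroboration sets C9, and acylal equilibration sets C15.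

Key step: step 5

Assumption: the phenyl group of (1R,2S,5R)-8-phenylmenthol is taken to cover the enol face whose reaction gives the (5S,10S) decalin; if the sense is opposite, the enantiomeric auxiliary is used in the same way, and the minor diastereomer is removed at 10 in either case.

**Route**

Step 1
Reactants: 1 β-cyclocitral
Product: 2 β-cyclogeraniol
Conditions: NaBH4, MeOH, 0 °C
Reagents that add atoms: none
Why: Borohydride 1,2-reduction of the hindered enal should give the allylic alcohol cleanly (carbonyl reduction).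

Step 2
Reactants: 2 β-cyclogeraniol
Product: 3 β-cyclogeranyl acetate
Conditions: Ac2O, pyridine, DMAP (cat.), CH2Cl2, rt
Reagents that add atoms: acetic anhydride, CC(=O)OC(C)=O
Why: DMAP-catalysed acylation turns the hydroxyl into an ionisable allylic leaving group.

Step 3
Reactants: 4 (−)-8-phenylmenthol; 5 2,2,6-trimethyl-4H-1,3-dioxin-4-one
Product: 6 (1R,2S,5R)-8-phenylmenthyl 3-oxobutanoate
Conditions: xylene, 140 °C, acetone distilled off
Reagents that add atoms: none
Why: Thermal retro-hetero-Diels–Alder cleavage of the dioxinone gives acetylketene, which the hindered alcohol traps (acetoacetylation); the auxiliary stereocentres are bought.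

Step 4
Reactants: 6 8-phenylmenthyl 3-oxobutanoate
Product: 8 1-(8-phenylmenthyloxy)-1,3-bis(trimethylsilyloxy)buta-1,3-diene, via mono(silyl) enol ether 7 (not isolated)
Conditions: Me3SiCl, Et3N, THF, rt; then LiN(i-Pr)2, THF, −78 °C; Me3SiCl
Reagents that add atoms: chlorotrimethylsilane, C[Si](C)(C)Cl
Why: Stepwise O-silylation (first the enol, then the γ-deprotonated dienolate) should give the 1,3-bis(silyloxy)diene, a γ-nucleophilic acetoacetate equivalent (silyl enol ether formation).

Step 5
Reactants: 3 β-cyclogeranyl acetate; 8 bis(silyl) dienol ether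
Product: 10 8-phenylmenthyl (1R,4aS,8aS)-5,5,8a-trimethyl-2-oxodecahydronaphthalene-1-carboxylate, via open-chain silyl enol ether 9 (not isolated)
Conditions: SnCl4 (2.2 equiv), CH2Cl2, −78 °C; then i-PrOH (1 equiv), −78 → 0 °C; aq. NaHCO3
Reagents that add atoms: none
Why: Proposed new method: SnCl4 ionises 3 to the β-cyclogeranyl allyl cation, the terminal (γ) carbon of 8 bonds to its unhindered primary terminus C6 with loss of the ester-oxygen silyl group to give the 3-silyloxy enoate 9, and the tin-chelated enolate formed from 9 then adds across C5=C10 as the proton freed from i-PrOH·SnCl4 goes to C5 and C9 bonds to C10. The closest known reaction types are the Lewis-acid γ-alkylation of 1,3-bis(silyloxy)dienes by SN1-active electrophiles and the SnCl4 cyclisation of methyl 3-oxo-5-(2,6,6-trimethylcyclohexenyl)pentanoate to the trans-decalin β-keto ester; face control of α-carbon bonding in chelated 8-phenylmenthyl β-keto esters is precedented in polyene ring closures. Ring B closes in a 6-endo-trig mode at the protonated C5=C10 bond with the enol carbon C9 as nucleophile, so the ring is the (3+3) sum of C6–C5–C10 and C7–C8–C9. Addition through a chair array puts H-5 and the C10 methyl trans, the C9 ester becomes equatorial by enolisation, and the absolute sense at C5/C10 is set by the phenyl group of the auxiliary covering one face of the chelated enol. The step needs C6 rather than C10 attack in the first bond (the C10 terminus is tertiary and flanked by the ring) and six- rather than five-ring closure (C5 lies next to the gem-dimethyl carbon and cannot be attacked); the minor diastereomer is removed by chromatography at 10.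

Step 6
Reactants: 10 decalin β-keto ester
Product: 11 8-phenylmenthyl (4aS,8aS)-5,5,8a-trimethyl-2-(trifluoromethylsulfonyloxy)-3,4,4a,5,6,7,8,8a-octahydronaphthalene-1-carboxylate
Conditions: NaH, THF, 0 °C; PhNTf2, 0 °C → rt
Reagents that add atoms: N-phenylbis(trifluoromethanesulfonimide), O=S(=O)(N(c1ccccc1)S(=O)(=O)C(F)(F)F)C(F)(F)F
Why: O-Sulfonylation of the sodium enolate fixes the C8=C9 enol as its triflate and removes the labile C9 centre (enol triflate formation).

Step 7
Reactants: 11 enol triflate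
Product: 12 8-phenylmenthyl (4aS,8aS)-2,5,5,8a-tetramethyl-3,4,4a,5,6,7,8,8a-octahydronaphthalene-1-carboxylate
Conditions: MeMgBr, Fe(acac)3 (5 mol%), THF/NMP, −30 → 0 °C
Reagents that add atoms: methylmagnesium bromide, C[Mg]Br
Why: Iron-catalysed Kumada-type coupling of β-(triflyloxy) enoates with MeMgBr tolerates the ester and should install the C8 methyl.

Step 8
Reactants: 12 β-methyl enoate
Product: 13 [(4aS,8aS)-2,5,5,8a-tetramethyl-3,4,4a,5,6,7,8,8a-octahydronaphthalen-1-yl]methanol
Conditions: LiAlH4, THF, 0 → 40 °C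
Reagents that add atoms: none
Why: Hydride 1,2-reduction of the hindered enoate should release the allylic alcohol and the auxiliary 4, which is recovered (ester reduction).

Step 9
Reactants: 14 itaconic acid 4-methyl ester
Product: 15 4-methoxy-4-oxo-2-[(phenylsulfanyl)methyl]butanoic acid (racemic)
Conditions: PhSH, Et3N (cat.), MeOH, rt
Reagents that add atoms: thiophenol, Sc1ccccc1
Why: Thia-Michael addition of the thiolate to the methylene terminus gives the β-thio acid; the new centre (C13) is racemic and is erased in step 19.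

Step 10
Reactants: 15 thio acid
Product: 17 4-[(phenylsulfanyl)methyl]oxolan-2-one, via hydroxy ester 16 (not isolated)
Conditions: BH3·SMe2, THF, 0 °C → rt; MeOH; TsOH (cat.), toluene, 60 °C
Reagents that add atoms: none
Why: Borane reduces the free carboxylic acid much faster than the methyl ester, and the γ-hydroxy ester lactonises under acid (chemoselective acid reduction, lactonisation).

Step 11
Reactants: 17 thio lactone building block
Product: 20 4-(tert-butyldimethylsilyloxy)-3-[(phenylsulfanyl)methyl]butanoic acid, via potassium hydroxy carboxylate 18 (not isolated), via bis(silyl) derivative 19 (not isolated)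
Conditions: KOH, MeOH/H2O, rt, evaporate; t-BuMe2SiCl, imidazole, DMF; K2CO3 (cat.), MeOH/H2O; citric acid, pH 5
Reagents that add atoms: potassium hydroxide, [K+].[OH-]; tert-butyl(chloro)dimethylsilane, CC(C)(C)[Si](C)(C)Cl
Why: Hydroxide opens the lactone at the acyl carbon (saponification), both oxygens are silylated, and selective solvolysis of the labile silyl ester should give the O-protected γ-hydroxy acid without relactonisation (silyl ether protection).

Step 12
Reactants: 13 allylic alcohol; 20 silyloxy acid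
Product: 21 allylic ester of 13 and 20 (both C13 epimers)
Conditions: DCC, DMAP (cat.), CH2Cl2, 0 °C → rt
Reagents that add atoms: none
Why: Steglich esterification joins the two halves; the C13 epimers are carried on together because C13 becomes trigonal in step 19.

Step 13
Reactants: 21 allylic ester
Product: 24 2-(1,5,5,8a-tetramethyl-2-methylidenedecahydronaphthalen-1-yl)-4-(tert-butyldimethylsilyloxy)-3-[(phenylsulfanyl)methyl]butanoic acid (C5, C8, C10, C14 as in 36), via silyl ketene acetal 22 (not isolated), via trimethylsilyl ester 23 (not isolated)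
Conditions: LiN(i-Pr)2, THF, −78 °C; Me3SiCl/Et3N, −78 °C → rt; toluene, 90 °C; 1 M HCl
Reagents that add atoms: none
Why: Ireland–Claisen rearrangement: kinetic enolisation in THF gives the ketene acetal with the C13 chain cis to the allylic oxygen, and the chair array on the α-face of C8=C9 (the β-face is covered by the axial C10 methyl) should form C8–C14 with 8β-methyl and 14R while moving the alkene to C9=C11.

Step 14
Reactants: 24 Claisen acid
Product: 26 4-[(tert-butyldimethylsilyloxy)methyl]-5-(phenylsulfanyl)-3-(decalinyl)oxolan-2-one (C13 and C16 epimers), via α-chloro sulfide 25 (not isolated)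
Conditions: N-chlorosuccinimide, pyridine, CH2Cl2, 0 °C → rt
Reagents that add atoms: none
Why: Chlorination of the sulfide at its only α-CH2 (C16) and displacement by the neighbouring carboxylate through the thionium ion should close the oxolanone (Pummerer-type oxidative lactonisation); both C16 epimers are usable.

Step 15
Reactants: 26 thio-lactone
Product: 29 (15S)-15-acetoxy-16-phenylthio oxolane with C12 silyl ether and C9=C11 alkene, via aluminium hemiacetal 27 (not isolated), via C15-epimeric acetate 28 (not isolated)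
Conditions: i-Bu2AlH, CH2Cl2, −78 °C; Ac2O, pyridine, DMAP, −78 → 0 °C; then BF3·OEt2 (5 mol%), Ac2O, CH2Cl2, −40 °C
Reagents that add atoms: acetic anhydride, CC(=O)OC(C)=O
Why: Reductive acetylation traps the tetrahedral aluminate before it can open, and because hydride enters anti to the C14 substituent (acetate cis) the acylal is then equilibrated through its oxocarbenium ion to the less hindered 14,15-trans acetate (15S).

Step 16
Reactants: 29 acetoxy acetal silyl ether
Product: 31 C12,C15-diacetate with 16-phenylthio oxolane and C9=C11 alkene, via primary alcohol 30 (not isolated)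
Conditions: Bu4NF/AcOH (1:1), THF, 0 °C → rt; then Ac2O, pyridine, DMAP (cat.), 0 °C
Reagents that add atoms: acetic anhydride, CC(=O)OC(C)=O
Why: Buffered fluoride should remove the primary silyl ether without touching the acylal, and immediate acetylation installs the C12 acetate (desilylation, acylation).

Step 17
Reactants: 31 diacetate alkene
Product: 33 C11 primary alcohol (9α-H), via alkylborane 32 (not isolated)
Conditions: BH3·THF, 0 °C → rt; Me3NO, THF, 60 °C; aq. work-up
Reagents that add atoms: trimethylamine N-oxide, C[N+](C)(C)[O-]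
Why: Anti-Markovnikov hydroboration of the exocyclic C9=C11 alkene from the α-face (the β-face carries the axial methyls on C8 and C10) should set 9α-H, and the amine oxide oxidises the C–B bond without oxidising the sulfide (hydroboration–oxidation).

Step 18
Reactants: 33 C11 alcohol
Product: 34 C11 aldehyde with 16-phenylthio oxolane
Conditions: Dess–Martin periodinane, NaHCO3, CH2Cl2, 0 °C → rt
Reagents that add atoms: none
Why: Buffered Dess–Martin oxidation should convert the hindered primary alcohol into the equatorial C11 aldehyde without oxidising the sulfide or epimerising C9.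

Step 19
Reactants: 34 aldehyde sulfide
Product: 36 target CNP0170308.1, via sulfoxide 35 (not isolated)
Conditions: mCPBA (1.0 equiv), CH2Cl2, −78 °C; then pyridine, toluene, 80 °C
Reagents that add atoms: none
Why: Low-temperature S-oxidation and thermal syn-elimination of the α-alkoxy sulfoxide, whose only β-hydrogen is H-13 (cis to sulfur in the major C16 epimer, the minor one reacting by ionisation), should unveil the C13=C16 enol ether regiospecifically and leave C14 and C15 untouched (sulfoxide elimination).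

**Compound list**

1 | β-cyclocitral (2,6,6-trimethylcyclohex-1-ene-1-carbaldehyde) | CC1=C(C=O)C(C)(C)CCC1 | starting material
2 | β-cyclogeraniol | CC1=C(CO)C(C)(C)CCC1 | intermediate
3 | β-cyclogeranyl acetate | CC(=O)OCC1=C(C)CCCC1(C)C | intermediate
4 | (−)-8-phenylmenthol, (1R,2S,5R)-5-methyl-2-(2-phenylpropan-2-yl)cyclohexan-1-ol | O[C@@H]1C[C@H](C)CC[C@H]1C(C)(C)c2ccccc2 | starting material
5 | 2,2,6-trimethyl-4H-1,3-dioxin-4-one | CC1=CC(=O)OC(C)(C)O1 | starting material
6 | (1R,2S,5R)-8-phenylmenthyl 3-oxobutanoate | CC(=O)CC(=O)O[C@@H]1C[C@H](C)CC[C@H]1C(C)(C)c2ccccc2 | intermediate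
7 | 8-phenylmenthyl 3-(trimethylsilyloxy)but-2-enoate | CC(O[Si](C)(C)C)=CC(=O)O[C@@H]1C[C@H](C)CC[C@H]1C(C)(C)c2ccccc2 | intermediate
8 | 1-(8-phenylmenthyloxy)-1,3-bis(trimethylsilyloxy)buta-1,3-diene | C=C(O[Si](C)(C)C)C=C(O[Si](C)(C)C)O[C@@H]1C[C@H](C)CC[C@H]1C(C)(C)c2ccccc2 | intermediate
9 | 8-phenylmenthyl 3-(trimethylsilyloxy)-5-(2,6,6-trimethylcyclohex-1-en-1-yl)pent-2-enoate (silyl enol ether of the open-chain β-keto ester) | CC1=C(CCC(O[Si](C)(C)C)=CC(=O)O[C@@H]2C[C@H](C)CC[C@H]2C(C)(C)c3ccccc3)C(C)(C)CCC1 | intermediate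
10 | 8-phenylmenthyl (1R,4aS,8aS)-5,5,8a-trimethyl-2-oxodecahydronaphthalene-1-carboxylate (5α-H, 10β-CH3, 9α-H) | O=C1CC[C@H]2C(C)(C)CCC[C@]2(C)[C@H]1C(=O)O[C@@H]3C[C@H](C)CC[C@H]3C(C)(C)c4ccccc4 | intermediate
11 | 8-phenylmenthyl (4aS,8aS)-5,5,8a-trimethyl-2-(trifluoromethylsulfonyloxy)-3,4,4a,5,6,7,8,8a-octahydronaphthalene-1-carboxylate | O=C(O[C@@H]3C[C@H](C)CC[C@H]3C(C)(C)c4ccccc4)C1=C(OS(=O)(=O)C(F)(F)F)CC[C@H]2C(C)(C)CCC[C@]12C | intermediate
12 | 8-phenylmenthyl (4aS,8aS)-2,5,5,8a-tetramethyl-3,4,4a,5,6,7,8,8a-octahydronaphthalene-1-carboxylate | O=C(O[C@@H]3C[C@H](C)CC[C@H]3C(C)(C)c4ccccc4)C1=C(C)CC[C@H]2C(C)(C)CCC[C@]12C | intermediate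
13 | [(4aS,8aS)-2,5,5,8a-tetramethyl-3,4,4a,5,6,7,8,8a-octahydronaphthalen-1-yl]methanol (drim-8-en-11-ol) | OCC1=C(C)CC[C@H]2C(C)(C)CCC[C@]12C | intermediate
14 | itaconic acid 4-methyl ester (4-methoxy-2-methylidene-4-oxobutanoic acid) | COC(=O)CC(=C)C(O)=O | starting material
15 | 4-methoxy-4-oxo-2-[(phenylsulfanyl)methyl]butanoic acid (racemic) | COC(=O)CC(CSc1ccccc1)C(O)=O | intermediate
16 | methyl 4-hydroxy-3-[(phenylsulfanyl)methyl]butanoate | COC(=O)CC(CO)CSc1ccccc1 | intermediate
17 | 4-[(phenylsulfanyl)methyl]oxolan-2-one (racemic) | O=C1CC(CSc2ccccc2)CO1 | intermediate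
18 | potassium 4-hydroxy-3-[(phenylsulfanyl)methyl]butanoate | [K+].[O-]C(=O)CC(CO)CSc1ccccc1 | intermediate
19 | tert-butyldimethylsilyl 4-(tert-butyldimethylsilyloxy)-3-[(phenylsulfanyl)methyl]butanoate | CC(C)(C)[Si](C)(C)OCC(CSc1ccccc1)CC(=O)O[Si](C)(C)C(C)(C)C | intermediate
20 | 4-(tert-butyldimethylsilyloxy)-3-[(phenylsulfanyl)methyl]butanoic acid (racemic) | CC(C)(C)[Si](C)(C)OCC(CSc1ccccc1)CC(O)=O | intermediate
21 | ester of 13 with 20 (both C13 epimers) | CC(C)(C)[Si](C)(C)OCC(CSc1ccccc1)CC(=O)OCC2=C(C)CC[C@H]3C(C)(C)CCC[C@]23C | intermediate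
22 | O-trimethylsilyl ketene acetal of 21, C13 chain cis to the allylic oxygen | CC(C)(C)[Si](C)(C)OCC(CSc1ccccc1)/C=C(\OCC2=C(C)CC[C@H]3C(C)(C)CCC[C@]23C)O[Si](C)(C)C | intermediate
23 | trimethylsilyl ester of 24 | C[Si](C)(C)OC(=O)[C@H](C(CO[Si](C)(C)C(C)(C)C)CSc1ccccc1)[C@]2(C)CC[C@H]3C(C)(C)CCC[C@]3(C)C2=C | intermediate
24 | Claisen acid: C15 carboxylic acid on C14; C8 quaternary (8β-CH3, C14 on the α-face, 14S sense of 36); C9=C11 methylidene; C12 silyl ether; C16 CH2SPh; C13 epimers | OC(=O)[C@H](C(CO[Si](C)(C)C(C)(C)C)CSc1ccccc1)[C@]2(C)CC[C@H]3C(C)(C)CCC[C@]3(C)C2=C | intermediate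
25 | 24 chlorinated at C16 (α-chloro sulfide) | OC(=O)[C@H](C(CO[Si](C)(C)C(C)(C)C)C(Cl)Sc1ccccc1)[C@]2(C)CC[C@H]3C(C)(C)CCC[C@]3(C)C2=C | intermediate
26 | thio-lactone: oxolan-2-one (C15=O) with 16-SPh, C12 silyl ether, C14 as in 36, C9=C11 alkene; C13 and C16 epimers | CC(C)(C)[Si](C)(C)OCC1C(Sc2ccccc2)OC(=O)[C@H]1[C@]3(C)CC[C@H]4C(C)(C)CCC[C@]4(C)C3=C | intermediate
27 | diisobutylaluminium hemiacetal of 26 | CC(C)(C)[Si](C)(C)OCC1C(Sc2ccccc2)OC(O[Al](CC(C)C)CC(C)C)[C@H]1[C@]3(C)CC[C@H]4C(C)(C)CCC[C@]4(C)C3=C | intermediate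
28 | 15-epi acetate (14,15-cis) | CC(C)(C)[Si](C)(C)OCC1C(Sc2ccccc2)O[C@@H](OC(C)=O)[C@H]1[C@]3(C)CC[C@H]4C(C)(C)CCC[C@]4(C)C3=C | intermediate
29 | (15S)-acetoxy acetal (14,15-trans), 16-SPh, C12 silyl ether, C9=C11 alkene | CC(C)(C)[Si](C)(C)OCC1C(Sc2ccccc2)O[C@H](OC(C)=O)[C@H]1[C@]3(C)CC[C@H]4C(C)(C)CCC[C@]4(C)C3=C | intermediate
30 | C12 alcohol of 29 | OCC1C(Sc2ccccc2)O[C@H](OC(C)=O)[C@H]1[C@]3(C)CC[C@H]4C(C)(C)CCC[C@]4(C)C3=C | intermediate
31 | C12,C15-diacetate, 16-SPh, C9=C11 alkene | CC(=O)OCC1C(Sc2ccccc2)O[C@H](OC(C)=O)[C@H]1[C@]3(C)CC[C@H]4C(C)(C)CCC[C@]4(C)C3=C | intermediate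
32 | C11 alkylborane of 31 (9α-H) | CC(=O)OCC1C(Sc2ccccc2)O[C@H](OC(C)=O)[C@H]1[C@]3(C)CC[C@H]4C(C)(C)CCC[C@]4(C)[C@H]3CB | intermediate
33 | C11 alcohol (9α-H, 9β-CH2OH), diacetate, 16-SPh | CC(=O)OCC1C(Sc2ccccc2)O[C@H](OC(C)=O)[C@H]1[C@]3(C)CC[C@H]4C(C)(C)CCC[C@]4(C)[C@H]3CO | intermediate
34 | C11 aldehyde, diacetate, 16-SPh | CC(=O)OCC1C(Sc2ccccc2)O[C@H](OC(C)=O)[C@H]1[C@]3(C)CC[C@H]4C(C)(C)CCC[C@]4(C)[C@H]3C=O | intermediate
35 | sulfoxide of 34 | CC(=O)OCC1C(S(=O)c2ccccc2)O[C@H](OC(C)=O)[C@H]1[C@]3(C)CC[C@H]4C(C)(C)CCC[C@]4(C)[C@H]3C=O | intermediate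
36 | CNP0170308.1: (5S,8R,9R,10S,14S,15R); 5α-H, 10β-CH3, 9β-CHO, 8β-CH3, 14,15-trans 15-acetoxy-2,3-dihydrofuran with C12 acetoxymethyl | CC(=O)OCC1=CO[C@H](OC(C)=O)[C@H]1[C@]1(C)CC[C@H]2C(C)(C)CCC[C@]2(C)[C@H]1C=O | target

**Step count and risks**

Total step count: 19. Longest linear sequence: 14 steps (1, 2, 5, 6, 7, 8, 12, 13, 14, 15, 16, 17, 18, 19).

Steps most likely to fail:

Step 5 (proposed new method). What may go wrong: the allyl cation loses a proton to the exocyclic diene before it is captured, the dienol ether is desilylated, or the auxiliary gives weak facial bias. Fallback, from 2 and 6, back at 10: alcohol 2 is treated with PBr3 (Et2O, 0 °C) to give β-cyclogeranyl bromide F1. The dianion of 6 (NaH, then n-BuLi, THF, 0 °C) is alkylated at its terminal carbon by F1 to give the open-chain β-keto ester F2, a known dianion γ-alkylation. F2 is then cyclised with SnCl4 in wet CH2Cl2, the known cation–olefin closure of this substrate class, to give 10 after chromatographic removal of the other diastereomer.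

Step 13. What may go wrong: the crowded rearrangement is slow, or the open-chain ketene acetal reacts through a boat-like array and delivers the C14 epimer.

Step 17. What may go wrong: the acetate and acylal groups are reduced or cleaved by borane, or sulfur is oxidised during C–B oxidation. Fallback, from 26, back at 33: the alkene of 26 is hydroborated and oxidised (BH3·THF; Me3NO) before any acetate is present to give the C11 alcohol F3. Silylation (Et3SiOTf, 2,6-lutidine) gives the triethylsilyl ether F4. Reductive acetylation and acylal equilibration as in step 15 give the acetoxy acetal F5. Bu4NF/AcOH removes both silyl groups to give the diol F6. The unhindered C12 hydroxyl is then acetylated selectively (Ac2O, 2,4,6-collidine, −20 °C) in the presence of the hindered C11 hydroxyl to return 33.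

**Further compounds**

F1 | step 5 | β-cyclogeranyl bromide | CC1=C(CBr)C(C)(C)CCC1
F2 | step 5 | 8-phenylmenthyl 3-oxo-5-(2,6,6-trimethylcyclohex-1-en-1-yl)pentanoate | CC1=C(CCC(=O)CC(=O)O[C@@H]2C[C@H](C)CC[C@H]2C(C)(C)c3ccccc3)C(C)(C)CCC1
F3 | step 17 | C11 alcohol of thio-lactone 26 (9α-H) | CC(C)(C)[Si](C)(C)OCC1C(Sc2ccccc2)OC(=O)[C@H]1[C@]3(C)CC[C@H]4C(C)(C)CCC[C@]4(C)[C@H]3CO
F4 | step 17 | C11 triethylsilyl ether of F3 | CC(C)(C)[Si](C)(C)OCC1C(Sc2ccccc2)OC(=O)[C@H]1[C@]3(C)CC[C@H]4C(C)(C)CCC[C@]4(C)[C@H]3CO[Si](CC)(CC)CC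
F5 | step 17 | (15S)-acetoxy acetal with C12 and C11 silyl ethers | CC(C)(C)[Si](C)(C)OCC1C(Sc2ccccc2)O[C@H](OC(C)=O)[C@H]1[C@]3(C)CC[C@H]4C(C)(C)CCC[C@]4(C)[C@H]3CO[Si](CC)(CC)CC
F6 | step 17 | C11,C12-diol with (15S)-acetoxy acetal | OCC1C(Sc2ccccc2)O[C@H](OC(C)=O)[C@H]1[C@]3(C)CC[C@H]4C(C)(C)CCC[C@]4(C)[C@H]3CO
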